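The route rests on the bond between C5 of the benzene ring of the dihydrobenzofuran and the side-chain carbinol carbon C1′. A nickel-catalysed enantioconvergent reductive cross-coupling joins a stereodefined cis-5-iodo-2,3-dihydrobenzofuran (C3 isovalerate in place, enal carried as its allylic alcohol) with racemic 1-chloroethyl senecioate. One operation forms C5–C1′, sets 1′S and brings in the senecioate. It exploits that C1′ is benzylic and acyloxy-substituted, hence accessible as a planar α-acyloxy radical. C1′ also lies para to O1, too remote from C2/C3 for substrate control, so the ligand alone decides. C2 and C3 arise together from one (S)-proline 5-enolexo aldol reaction.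

Key step: step 7

Assumption: the sense of induction of the chiral ligand in step 7 cannot be read from the structure, so it is calibrated on 4-iodoanisole and the antipode that gives the S ester is used.

Step 1
Reactants: 1 5-iodosalicylaldehyde; 2 chloroacetone
Product: 3 5-iodo-2-(2-oxopropoxy)benzaldehyde
Conditions: K2CO3 (1.1 equiv), DMF, 0 °C → rt
Reagents that add atoms: none
Why: Williamson ether synthesis in which the phenoxide displaces the activated α-chloro ketone, while the low temperature and the small excess of weak base should keep the product from the base-induced aldol condensation (Rap–Stoermer pathway).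

Step 2
Reactants: 3 5-iodo-2-(2-oxopropoxy)benzaldehyde
Product: 4 1-[(2S,3R)-3-hydroxy-5-iodo-2,3-dihydro-1-benzofuran-2-yl]ethan-1-one (2,3-cis)
Conditions: (S)-proline (30 mol %), DMF, rt
Reagents that add atoms: none
Why: Proline-catalysed intramolecular 5-enolexo aldol reaction (enamine activation of the acetonyl ketone, carboxylic-acid activation of the aldehyde), in which the short aryl tether forces O1 and C3a onto the same side so that the cis ring forms, and the (S)-catalyst should shield one enamine face and set 2S and 3R in one event.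

Step 3
Reactants: 4 1-[(2S,3R)-3-hydroxy-5-iodo-2,3-dihydro-1-benzofuran-2-yl]ethan-1-one
Product: 5 (2R,3R)-5-iodo-2-(prop-1-en-2-yl)-2,3-dihydro-1-benzofuran-3-ol (cis)
Conditions: Tebbe reagent (2.5 equiv), pyridine (cat.), THF/toluene, −40 → 0 °C
Reagents that add atoms: Tebbe reagent [CH2]=[Ti+2].[cH-]1cccc1.[cH-]1cccc1.C[Al](C)Cl
Why: Tebbe methylenation, whose non-basic titanium methylidene converts the ketone into the isopropenyl group at low temperature without enolising C2, so the geometry is kept (the C2 descriptor changes from S to R only through the CIP priorities) and the free hydroxyl, which uses up the first equivalent, returns on work-up.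

Step 4
Reactants: 5 (2R,3R)-5-iodo-2-(prop-1-en-2-yl)-2,3-dihydro-1-benzofuran-3-ol; 6 3-methylbutanoyl chloride (isovaleryl chloride)
Product: 7 (2R,3R)-5-iodo-2-(prop-1-en-2-yl)-2,3-dihydro-1-benzofuran-3-yl 3-methylbutanoate
Conditions: pyridine (2 equiv), DMAP (5 mol %), CH2Cl2, 0 °C
Reagents that add atoms: none
Why: DMAP-catalysed O-acylation of the only hydroxyl group, which breaks no bond at C3 and therefore keeps both stereocentres.

Step 5
Reactants: 7 (2R,3R)-5-iodo-2-(prop-1-en-2-yl)-2,3-dihydro-1-benzofuran-3-yl 3-methylbutanoate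
Product: 8 (2R,3R)-2-(3-hydroxyprop-1-en-2-yl)-5-iodo-2,3-dihydro-1-benzofuran-3-yl 3-methylbutanoate
Conditions: SeO2 (0.4 equiv), t-BuOOH (3 equiv, decane), CH2Cl2, 0 °C → rt
Reagents that add atoms: selenium dioxide O=[Se]=O (oxygen carrier); tert-butyl hydroperoxide CC(C)(C)OO (terminal oxygen source)
Why: Riley-type allylic hydroxylation (ene reaction at the terminal CH2, then [2,3]-sigmatropic shift) that should take a hydrogen from the free methyl group rather than from the hindered, O1-deactivated C2–H, and that is placed here because no second allylic methyl group (senecioate) is present yet.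

Step 6
Reactants: 9 3-methylbut-2-enoyl chloride (senecioyl chloride); 10 acetaldehyde
Product: 11 rac-1-chloroethyl 3-methylbut-2-enoate
Conditions: ZnCl2 (2 mol %), CH2Cl2, −10 °C → rt, then distillation
Reagents that add atoms: none
Why: Lewis-acid-catalysed addition of an acyl chloride across an aldehyde carbonyl (α-chloroalkyl ester synthesis), atom-economical and needed only in racemic form.

Step 7
Reactants: 8 (2R,3R)-2-(3-hydroxyprop-1-en-2-yl)-5-iodo-2,3-dihydro-1-benzofuran-3-yl 3-methylbutanoate; 11 rac-1-chloroethyl 3-methylbut-2-enoate (1.8 equiv)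
Product: 13 (2R,3R)-2-(3-hydroxyprop-1-en-2-yl)-5-[(1S)-1-(3-methylbut-2-enoyloxy)ethyl]-2,3-dihydro-1-benzofuran-3-yl 3-methylbutanoate, via 1-(3-methylbut-2-enoyloxy)ethyl radical 12 (not isolated)
Conditions: NiBr2·glyme (10 mol %), C2-symmetric bi(oxazoline) ligand L* (4,4′-di(heptan-4-yl)-BiOX, 12 mol %), Mn (3 equiv), DMA/THF, 5 °C
Reagents that add atoms: none
Why: Mn reduces nickel to L*Ni(0), which inserts into the C5–I bond of 8, while a Ni(I) species abstracts chlorine from 11 to release the planar radical 12, so both enantiomers of 11 funnel into one intermediate that is captured at the chiral aryl-nickel(II) centre, and C5–C1′ forms by reductive elimination from Ni(III). The closest known reaction type is the nickel-catalysed enantioconvergent reductive cross-electrophile coupling of aryl iodides with racemic α-chloroalkyl esters and related α-heteroatom secondary alkyl halides. No ring is closed. The only new stereocentre, C1′ (S), is controlled by the ligand alone, because C2 and C3 sit on the other ring, too far from nickel to match or mismatch. The step needs cross- over homo-coupling, secured by the different activation modes (two-electron oxidative addition for the sp2 iodide, halogen abstraction for the activated sp3 chloride used in excess), and it needs 12 to spare the alkenes, secured by carrying the enal as an unactivated allylic alcohol and by the β,β-disubstitution of the senecioate. The benzylic esters at C3 and C1′ and the allylic C2–O1 ether are expected to survive because N-ligated nickel at 5 °C engages the aryl iodide far faster than C–O bonds.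

Step 8
Reactants: 13 (2R,3R)-2-(3-hydroxyprop-1-en-2-yl)-5-[(1S)-1-(3-methylbut-2-enoyloxy)ethyl]-2,3-dihydro-1-benzofuran-3-yl 3-methylbutanoate
Product: 14 (2R,3R)-5-[(1S)-1-(3-methylbut-2-enoyloxy)ethyl]-2-(3-oxoprop-1-en-2-yl)-2,3-dihydro-1-benzofuran-3-yl 3-methylbutanoate (target)
Conditions: activated MnO2 (15 equiv), CH2Cl2, rt
Reagents that add atoms: none
Why: MnO2 oxidation, selective for the primary allylic alcohol and run under neutral heterogeneous conditions, so that neither the ionisable p-alkoxybenzylic ester at C1′ nor the C3 ester (elimination to the benzofuran) should be disturbed.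

Compound list
1 | 5-iodosalicylaldehyde (2-hydroxy-5-iodobenzaldehyde) | O=Cc1cc(I)ccc1O | starting material
2 | chloroacetone | CC(=O)CCl | starting material
3 | 5-iodo-2-(2-oxopropoxy)benzaldehyde | CC(=O)COc1ccc(I)cc1C=O | intermediate
4 | 1-[(2S,3R)-3-hydroxy-5-iodo-2,3-dihydro-1-benzofuran-2-yl]ethan-1-one | CC(=O)[C@H]1Oc2ccc(I)cc2[C@H]1O | intermediate
5 | (2R,3R)-5-iodo-2-(prop-1-en-2-yl)-2,3-dihydro-1-benzofuran-3-ol | C=C(C)[C@H]1Oc2ccc(I)cc2[C@H]1O | intermediate
6 | 3-methylbutanoyl chloride | CC(C)CC(=O)Cl | starting material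
7 | (2R,3R)-5-iodo-2-(prop-1-en-2-yl)-2,3-dihydro-1-benzofuran-3-yl 3-methylbutanoate | C=C(C)[C@H]1Oc2ccc(I)cc2[C@H]1OC(=O)CC(C)C | intermediate
8 | (2R,3R)-2-(3-hydroxyprop-1-en-2-yl)-5-iodo-2,3-dihydro-1-benzofuran-3-yl 3-methylbutanoate | C=C(CO)[C@H]1Oc2ccc(I)cc2[C@H]1OC(=O)CC(C)C | intermediate
9 | 3-methylbut-2-enoyl chloride | CC(C)=CC(=O)Cl | starting material
10 | acetaldehyde | CC=O | starting material
11 | rac-1-chloroethyl 3-methylbut-2-enoate | CC(Cl)OC(=O)C=C(C)C | intermediate
12 | 1-(3-methylbut-2-enoyloxy)ethyl radical | C[CH]OC(=O)C=C(C)C | intermediate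
13 | (2R,3R)-2-(3-hydroxyprop-1-en-2-yl)-5-[(1S)-1-(3-methylbut-2-enoyloxy)ethyl]-2,3-dihydro-1-benzofuran-3-yl 3-methylbutanoate | C=C(CO)[C@H]1Oc2ccc([C@H](C)OC(=O)C=C(C)C)cc2[C@H]1OC(=O)CC(C)C | intermediate
14 | (2R,3R)-5-[(1S)-1-(3-methylbut-2-enoyloxy)ethyl]-2-(3-oxoprop-1-en-2-yl)-2,3-dihydro-1-benzofuran-3-yl 3-methylbutanoate | C=C(C=O)[C@H]1Oc2ccc([C@H](C)OC(=O)C=C(C)C)cc2[C@H]1OC(=O)CC(C)C | target

Total step count: 8. Longest linear sequence: 7 steps (1, 2, 3, 4, 5, 7, 8).

Steps most likely to fail

Step 7.
- **Risk:** the chloride may be consumed by reduction, β-hydride elimination, dimerisation or alkylation of the free hydroxyl group faster than the electron-rich aryl iodide enters the cycle.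
- **Risk:** the ligand may discriminate poorly between methyl and acyloxy at nickel, or low-valent nickel may ionise the allylic C2–O1 bond.
- **Fallback (two-electron C–C bond formation followed by catalyst-controlled reduction):** it sets out from 7. Stille coupling with tributyl(1-ethoxyvinyl)stannane (Pd(PPh3)4, CuI, DMF, 50 °C) gives the aryl enol ether F1. Brief hydrolysis with dilute aqueous oxalic acid gives the methyl ketone F2. Noyori–Ikariya transfer hydrogenation with RuCl[(S,S)-TsDPEN](p-cymene) in HCO2H/Et3N should give the (S)-carbinol F3. Steglich esterification with 3-methylbut-2-enoic acid gives the isopropenyl diester F4. SeO2/t-BuOOH hydroxylation of the isopropenyl methyl group, with the electron-poor senecioate alkene expected to react more slowly, comes back to the route at 13.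

Step 3.
- **Risk:** Lewis-acidic aluminium and titanium species may trigger retro-aldol ring opening, epimerisation at C2 or dehydration to the aromatic benzofuran before methylenation is complete.
- **Fallback (carbonyl addition followed by elimination):** it sets out from 4. MeMgCl (3 equiv, THF, −78 °C) gives the cis-diol F5. Acylation of the secondary hydroxyl group with 6 (pyridine, DMAP) leaves the tertiary one free and gives the hydroxy ester F6. Burgess dehydration of the tertiary alcohol towards a methyl group comes back to the route at 7, so that 5 is bypassed.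

Step 5.
- **Risk:** over-oxidation to the aldehyde level, a sluggish ene reaction because the alkene is deactivated by the allylic O1, or abstraction of C2–H with loss of the ring.
- **Fallback (epoxidation and isomerisation instead of C–H oxidation):** it sets out from 7. Buffered mCPBA (NaHCO3, CH2Cl2, 0 °C) gives the oxirane F7 as an epimer mixture, which is of no consequence because this centre is lost again. TMSOTf/DBU opens it at the tertiary carbon and eliminates towards the methyl group to give the allyl silyl ether F8. Dilute aqueous citric acid in THF removes the silyl group and comes back to the route at 8.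

Further compounds
F1 | step 7 | (2R,3R)-5-(1-ethoxyethenyl)-2-(prop-1-en-2-yl)-2,3-dihydro-1-benzofuran-3-yl 3-methylbutanoate | C=C(C)[C@H]1Oc2ccc(C(=C)OCC)cc2[C@H]1OC(=O)CC(C)C
F2 | step 7 | (2R,3R)-5-acetyl-2-(prop-1-en-2-yl)-2,3-dihydro-1-benzofuran-3-yl 3-methylbutanoate | C=C(C)[C@H]1Oc2ccc(C(C)=O)cc2[C@H]1OC(=O)CC(C)C
F3 | step 7 | (2R,3R)-5-[(1S)-1-hydroxyethyl]-2-(prop-1-en-2-yl)-2,3-dihydro-1-benzofuran-3-yl 3-methylbutanoate | C=C(C)[C@H]1Oc2ccc([C@H](C)O)cc2[C@H]1OC(=O)CC(C)C
F4 | step 7 | (2R,3R)-5-[(1S)-1-(3-methylbut-2-enoyloxy)ethyl]-2-(prop-1-en-2-yl)-2,3-dihydro-1-benzofuran-3-yl 3-methylbutanoate | C=C(C)[C@H]1Oc2ccc([C@H](C)OC(=O)C=C(C)C)cc2[C@H]1OC(=O)CC(C)C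
F5 | step 3 | (2S,3R)-2-(2-hydroxypropan-2-yl)-5-iodo-2,3-dihydro-1-benzofuran-3-ol | CC(C)(O)[C@H]1Oc2ccc(I)cc2[C@H]1O
F6 | step 3 | (2S,3R)-2-(2-hydroxypropan-2-yl)-5-iodo-2,3-dihydro-1-benzofuran-3-yl 3-methylbutanoate | CC(C)(O)[C@H]1Oc2ccc(I)cc2[C@H]1OC(=O)CC(C)C
F7 | step 5 | (2S,3R)-5-iodo-2-(2-methyloxiran-2-yl)-2,3-dihydro-1-benzofuran-3-yl 3-methylbutanoate (epimer mixture at the oxirane carbon) | CC1(CO1)[C@H]2Oc3ccc(I)cc3[C@H]2OC(=O)CC(C)C
F8 | step 5 | (2R,3R)-5-iodo-2-[3-(trimethylsilyloxy)prop-1-en-2-yl]-2,3-dihydro-1-benzofuran-3-yl 3-methylbutanoate | C=C(CO[Si](C)(C)C)[C@H]1Oc2ccc(I)cc2[C@H]1OC(=O)CC(C)C
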